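**Retrosynthetic overview**
1. ε-Lactone (last ring): Yamaguchi closure of the C16 acid onto the C12 hydroxyl; the acid comes from allylic oxidation of an isopropenyl group.
2. Oxolane (third ring): syn-oxidative cyclisation of the C4 hydroxyl across the (E)-C7=C8 alkene of a 14-membered ketone sets C7 and C8.
3. 14-Membered carbocycle (second ring): Claisen ring expansion of the 2-methylene derivative of a 12-membered lactone forms C9–C10, the C11 ketone and the (E)-alkene.
4. 12-Membered lactone (first ring): the C7 alkoxide opens a lactic-acid-derived dioxolanone (C11/C12) that was alkylated at C12 by a C13 iodide; C2–C3 comes from acylating a carvone-derived lactone enolate with a linalool-derived oxolane acid.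
5. Stereocentres: C1 from (R)-carvone, C4 from (R)-linalool, C12 from (S)-lactic acid; C3, C7 and C8 by substrate control.

Numbering used below (cembrane type): C1 = CH bearing the acrylate carbon C15; C3 = CHOH; C4 and C7 = oxolane carbons; C8 = C(CH3)OH; C11 = ketone; C12 = O–C(CH3); C16 = lactone carbonyl. Target = (1R,3S,4R,7R,8R,12R).
Assumption: centres that are erased later (the acetal carbon in 2–4, 11, 13–18, 22 and 23, C2 of 13 and 14, the C7 carbinol in 24–27) are carried as mixtures.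

**Step 1**
Reactants: 1 (R)-(−)-linalool
Product: 3 (2R)-2-ethenyl-5-methoxy-2-methyloxolane, via lactol 2 (not isolated)
Conditions: O3 (1.0 equiv), CH2Cl2/MeOH, −78 °C; Me2S; then p-TsOH (cat.), MeOH, rt
Reagents that add atoms: methanol CO
Why: Criegee ozonolysis cleaves only the electron-rich trisubstituted alkene and Fischer acetalisation caps the lactol, leaving the linalool carbinol carbon (future C4, R) untouched.

**Step 2**
Reactants: 3 (2R)-2-ethenyl-5-methoxy-2-methyloxolane
Product: 5 (2R)-5-methoxy-2-methyloxolane-2-carboxylic acid, via aldehyde 4 (not isolated)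
Conditions: O3, CH2Cl2, −78 °C; PPh3; then NaClO2, NaH2PO4, 2-methyl-2-butene, t-BuOH/H2O, rt
Reagents that add atoms: ozone O=[O+][O-]; sodium chlorite (NaClO2) [Na+].[O-]Cl=O
Why: Ozonolysis of the vinyl group followed by Pinnick oxidation gives the C3 acid without touching the quaternary centre.

**Step 3**
Reactants: 6 (R)-(−)-carvone
Product: 7 (1R,4R,6R)-1-methyl-4-(prop-1-en-2-yl)-7-oxabicyclo[4.1.0]heptan-2-one
Conditions: 30% H2O2, NaOH (cat.), MeOH, 0 °C
Reagents that add atoms: hydrogen peroxide OO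
Why: Weitz–Scheffer epoxidation attacks only the enone, anti to the isopropenyl group (both epoxide centres are destroyed in step 4).

**Step 4**
Reactants: 7 carvone oxide
Product: 8 (3R)-5-oxo-3-(prop-1-en-2-yl)pentanoic acid
Conditions: H5IO6 (2.5 equiv), THF/H2O, 0 °C → rt
Reagents that add atoms: water O; orthoperiodic acid OI(=O)(O)(O)(O)O
Why: Epoxide hydration and two Malaprade cleavages excise the C(O)–C(CH3) unit as acetic acid, leaving the carvone centre (future C1) with one acid arm and one aldehyde arm.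

**Step 5**
Reactants: 8 (3R)-5-oxo-3-(prop-1-en-2-yl)pentanoic acid
Product: 10 (4R)-4-(prop-1-en-2-yl)oxan-2-one, via hydroxy acid 9 (not isolated)
Conditions: NaBH4, EtOH, 0 °C; then 2 M HCl, rt
Reagents that add atoms: none
Why: Borohydride reduces only the aldehyde and acidification lactonises the 5-hydroxy acid.

**Step 6**
Reactants: 5 (2R)-5-methoxy-2-methyloxolane-2-carboxylic acid; 10 (4R)-4-(prop-1-en-2-yl)oxan-2-one
Product: 13 (4R)-3-[(2R)-5-methoxy-2-methyloxolane-2-carbonyl]-4-(prop-1-en-2-yl)oxan-2-one, via acyl imidazole 11 (not isolated), via lactone enolate 12 (not isolated)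
Conditions: 5, CDI, THF, rt; 10, LiN(SiMe3)2 (2.1 equiv), THF, −78 °C; combine, −78 → 0 °C; aq. NH4Cl
Reagents that add atoms: none
Why: Crossed Claisen C-acylation of the lactone enolate joins C2 to C3; neither pool stereocentre is enolisable.

**Step 7**
Reactants: 13 keto lactone
Product: 15 (3R)-5-hydroxy-1-[(2R)-5-methoxy-2-methyloxolan-2-yl]-3-(prop-1-en-2-yl)pentan-1-one, via keto acid 14 (not isolated)
Conditions: LiOH, THF/H2O, 0 °C → rt; then 1 M HCl to pH 4, 45 °C
Reagents that add atoms: none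
Why: Saponification and decarboxylation of the β-keto acid (acetoacetic-ester type ketone synthesis) leave the C3 ketone and free the C13 hydroxyl.

**Step 8**
Reactants: 15 keto alcohol
Product: 16 (1S,3R)-1-[(2R)-5-methoxy-2-methyloxolan-2-yl]-3-(prop-1-en-2-yl)pentane-1,5-diol
Conditions: Zn(BH4)2, Et2O, −30 °C
Reagents that add atoms: none
Why: Chelation-controlled reduction (Cram cyclic model): zinc bridges the ketone and oxolane oxygens and hydride enters from the face of the C4 methyl group, giving the 3S carbinol.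

**Step 9**
Reactants: 16 diol
Product: 17 (1S,3S)-5-iodo-1-[(2R)-5-methoxy-2-methyloxolan-2-yl]-3-(prop-1-en-2-yl)pentan-1-ol
Conditions: PPh3, I2, imidazole, CH2Cl2, 0 °C (16 added to the pre-mixed reagents)
Reagents that add atoms: iodine II
Why: Appel-type iodination takes place only at the primary hydroxyl; the neopentyl-like secondary hydroxyl is inert (the descriptor at C1 changes by priority only).

**Step 10**
Reactants: 17 iodo alcohol
Product: 18 tert-butyldimethylsilyl ether of 17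
Conditions: TBSOTf, 2,6-lutidine, CH2Cl2, −40 °C
Reagents that add atoms: tert-butyldimethylsilyl triflate CC(C)(C)[Si](C)(C)OS(=O)(=O)C(F)(F)F
Why: Silylation masks the C3 hydroxyl for the enolate, rhenium and lactonisation steps.

**Step 11**
Reactants: 19 (S)-lactic acid
Product: 20 (2S,5S)-2-tert-butyl-5-methyl-1,3-dioxolan-4-one
Conditions: pivalaldehyde, p-TsOH (cat.), pentane, reflux (Dean–Stark); crystallisation at −78 °C
Reagents that add atoms: pivalaldehyde CC(C)(C)C=O
Why: Seebach acetalisation gives the thermodynamically preferred cis acetal, so the lactate centre fixes the acetal carbon.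

**Step 12**
Reactants: 20 (2S,5S)-2-tert-butyl-5-methyl-1,3-dioxolan-4-one; 18 silyl ether iodide
Product: 22 (2S,5R)-2-tert-butyl-5-methyl-5-[(3R,5S)-5-(tert-butyldimethylsilyloxy)-5-[(2R)-5-methoxy-2-methyloxolan-2-yl]-3-(prop-1-en-2-yl)pentyl]-1,3-dioxolan-4-one, via dioxolanone enolate 21 (not isolated)
Conditions: LiN(i-Pr)2, THF, −78 °C; then 18, DMPU, −78 → −25 °C
Reagents that add atoms: none
Why: Seebach self-regeneration of stereocentres: the enolate is alkylated anti to the tert-butyl group, so the chain takes the place of the lactate hydrogen and C12 is formed as R.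

**Step 13**
Reactants: 22 alkylated dioxolanone
Product: 23 lactol (22 with OCH3 replaced by OH)
Conditions: AcOH/THF/H2O (3:1:1), 40 °C
Reagents that add atoms: water O
Why: Hydrolysis of the furanoside-type methyl acetal is far faster than that of the acylal or the hindered silyl ether.

**Step 14**
Reactants: 23 lactol
Product: 24 (2S,5R)-2-tert-butyl-5-[(3R,5S,6R)-5-(tert-butyldimethylsilyloxy)-6,9-dihydroxy-6,10-dimethyl-3-(prop-1-en-2-yl)undec-10-enyl]-5-methyl-1,3-dioxolan-4-one
Conditions: 2-bromopropene, CrCl2 (6 equiv), NiCl2 (2 mol %), DMF, rt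
Reagents that add atoms: 2-bromopropene CC(Br)=C
Why: Nozaki–Hiyama–Kishi addition to the open hydroxy-aldehyde form is aldehyde-selective and spares the dioxolanone; the C7 carbinol mixture is erased in step 16.

**Step 15**
Reactants: 24 allylic diol
Product: 26 bis(trimethylsilyl) ether of the 12-membered lactone, via macrolactone diol 25 (not isolated)
Conditions: NaH (2.2 equiv), THF (1 mM), 0 → 40 °C; then Me3SiCl, 0 °C
Reagents that add atoms: chlorotrimethylsilane C[Si](C)(C)Cl
Why: Alkoxide transacylation: the C7 alkoxide opens the activated dioxolanone ester with loss of pivalaldehyde to give the 12-membered lactone (the C4 alkoxide would need a 9-membered ring), and the two tertiary alkoxides are silylated in the same flask.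

**Step 16**
Reactants: 26 silylated 12-membered lactone
Product: 29 (2R,5R,7S,8R,11E)-7-(tert-butyldimethylsilyloxy)-2,8-dihydroxy-2,8,12-trimethyl-5-(prop-1-en-2-yl)cyclotetradec-11-en-1-one, via enol ether 27 (not isolated), via silyl ketone 28 (not isolated)
Conditions: Cp2TiMe2 (3 equiv), toluene, 75 °C, dark; then 135 °C, sealed tube; then PPTS, MeOH, rt
Reagents that add atoms: Cp2TiMe2 C[Ti](C)(C1C=CC=C1)C1C=CC=C1
Why: Petasis methylenation makes the allyl vinyl ether, and its Claisen [3,3]-rearrangement through a chair with C6 pseudo-equatorial forms C9–C10, the C11 ketone and the (E)-alkene while expanding the ring from 12 to 14 members.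

**Step 17**
Reactants: 29 14-membered hydroxy ketone
Product: 30 oxolane-bridged ketone (O on C4 bonded to C7, OH on C8; 4R,7R,8R)
Conditions: Re2O7 (1.5 equiv), 2,6-lutidine, CH2Cl2, rt
Reagents that add atoms: dirhenium heptoxide (Re2O7) O=[Re](=O)(=O)O[Re](=O)(=O)=O
Why: Kennedy oxidative cyclisation: the perrhenate ester of the C4 hydroxyl adds suprafacially ([3+2]) to the (E)-alkene with the bulky C3 side of C4 pseudo-equatorial, so the 2,5-trans oxolane forms and C7 and C8 are both R.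

**Step 18**
Reactants: 30 oxolane-bridged ketone
Product: 31 allylic alcohol (isopropenyl CH3 converted into CH2OH)
Conditions: SeO2 (0.3 equiv), t-BuOOH, CH2Cl2, rt
Reagents that add atoms: tert-butyl hydroperoxide CC(C)(C)OO
Why: Sharpless–Umbreit allylic oxidation (ene reaction then [2,3]-shift) attacks the methyl group of the only alkene left.

**Step 19**
Reactants: 31 allylic alcohol
Product: 33 acrylic acid (C16 acid), via enal 32 (not isolated)
Conditions: MnO2, CH2Cl2, rt; filter; then NaClO2, NaH2PO4, 2-methyl-2-butene, t-BuOH/H2O, rt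
Reagents that add atoms: sodium chlorite (NaClO2) [Na+].[O-]Cl=O
Why: Allylic alcohol oxidation followed by Pinnick oxidation gives the α-methylene acid without touching the ketone or the tertiary alcohols.

**Step 20**
Reactants: 33 seco acid
Product: 35 3-O-tert-butyldimethylsilyl ether of the target, via mixed anhydride 34 (not isolated)
Conditions: 2,4,6-trichlorobenzoyl chloride, Et3N, THF, rt; then DMAP, toluene (2 mM), 80 °C
Reagents that add atoms: none
Why: Yamaguchi lactonisation closes the 7-membered ring on the C12 hydroxyl, because C3 is silylated and the C8 hydroxyl would need an 11-membered ring.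

**Step 21**
Reactants: 35 silyl ether of the target
Product: 36 CNP0266269.1
Conditions: HF·pyridine, THF, 0 °C → rt
Reagents that add atoms: none
Why: Fluoride-mediated desilylation frees the C3 hydroxyl under mildly acidic conditions that spare the α-methylene lactone.

**Compound list**
1 | (R)-(−)-linalool | C=C[C@](C)(O)CCC=C(C)C | starting material
2 | (5R)-5-ethenyl-5-methyloxolan-2-ol (anomers) | C=C[C@@]1(C)CCC(O)O1 | intermediate
3 | (2R)-2-ethenyl-5-methoxy-2-methyloxolane (anomers) | C=C[C@@]1(C)CCC(OC)O1 | intermediate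
4 | (2R)-5-methoxy-2-methyloxolane-2-carbaldehyde | O=C[C@@]1(C)CCC(OC)O1 | intermediate
5 | (2R)-5-methoxy-2-methyloxolane-2-carboxylic acid | OC(=O)[C@@]1(C)CCC(OC)O1 | intermediate
6 | (R)-(−)-carvone | CC1=CC[C@H](CC1=O)C(C)=C | starting material
7 | (1R,4R,6R)-1-methyl-4-(prop-1-en-2-yl)-7-oxabicyclo[4.1.0]heptan-2-one | CC(=C)[C@@H]1C[C@H]2O[C@@]2(C)C(=O)C1 | intermediate
8 | (3R)-5-oxo-3-(prop-1-en-2-yl)pentanoic acid | CC(=C)[C@H](CC=O)CC(O)=O | intermediate
9 | (3R)-5-hydroxy-3-(prop-1-en-2-yl)pentanoic acid | CC(=C)[C@H](CCO)CC(O)=O | intermediate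
10 | (4R)-4-(prop-1-en-2-yl)oxan-2-one | CC(=C)[C@@H]1CCOC(=O)C1 | intermediate
11 | acyl imidazole of 5 | O=C(n1ccnc1)[C@@]2(C)CCC(OC)O2 | intermediate
12 | lithium enolate of 10 | CC(=C)[C@@H]1CCOC([O-])=C1.[Li+] | intermediate
13 | (4R)-3-[(2R)-5-methoxy-2-methyloxolane-2-carbonyl]-4-(prop-1-en-2-yl)oxan-2-one | CC(=C)[C@@H]1CCOC(=O)C1C(=O)[C@@]2(C)CCC(OC)O2 | intermediate
14 | (3R)-5-hydroxy-2-[(2R)-5-methoxy-2-methyloxolane-2-carbonyl]-3-(prop-1-en-2-yl)pentanoic acid | CC(=C)[C@H](CCO)C(C(O)=O)C(=O)[C@@]1(C)CCC(OC)O1 | intermediate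
15 | (3R)-5-hydroxy-1-[(2R)-5-methoxy-2-methyloxolan-2-yl]-3-(prop-1-en-2-yl)pentan-1-one | CC(=C)[C@H](CCO)CC(=O)[C@@]1(C)CCC(OC)O1 | intermediate
16 | (1S,3R)-1-[(2R)-5-methoxy-2-methyloxolan-2-yl]-3-(prop-1-en-2-yl)pentane-1,5-diol | CC(=C)[C@H](CCO)C[C@H](O)[C@@]1(C)CCC(OC)O1 | intermediate
17 | (1S,3S)-5-iodo-1-[(2R)-5-methoxy-2-methyloxolan-2-yl]-3-(prop-1-en-2-yl)pentan-1-ol | CC(=C)[C@H](CCI)C[C@H](O)[C@@]1(C)CCC(OC)O1 | intermediate
18 | tert-butyldimethylsilyl ether of 17 | CC(=C)[C@H](CCI)C[C@H](O[Si](C)(C)C(C)(C)C)[C@@]1(C)CCC(OC)O1 | intermediate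
19 | (S)-lactic acid | C[C@H](O)C(O)=O | starting material
20 | (2S,5S)-2-tert-butyl-5-methyl-1,3-dioxolan-4-one | C[C@@H]1O[C@@H](OC1=O)C(C)(C)C | intermediate
21 | lithium enolate of 20 | CC1=C([O-])O[C@H](O1)C(C)(C)C.[Li+] | intermediate
22 | (2S,5R)-dioxolanone alkylated at C5 with the C13–C3 chain (methyl acetal) | C[C@]1(CC[C@H](C[C@H](O[Si](C)(C)C(C)(C)C)[C@@]2(C)CCC(OC)O2)C(C)=C)O[C@@H](OC1=O)C(C)(C)C | intermediate
23 | lactol from 22 | C[C@]1(CC[C@H](C[C@H](O[Si](C)(C)C(C)(C)C)[C@@]2(C)CCC(O)O2)C(C)=C)O[C@@H](OC1=O)C(C)(C)C | intermediate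
24 | allylic diol (C4 and C7 hydroxyls free, dioxolanone intact) | C[C@]1(CC[C@H](C[C@H](O[Si](C)(C)C(C)(C)C)[C@](C)(O)CCC(O)C(C)=C)C(C)=C)O[C@@H](OC1=O)C(C)(C)C | intermediate
25 | (3R,6R,8S,9R)-8-(tert-butyldimethylsilyloxy)-3,9-dihydroxy-3,9-dimethyl-6,12-di(prop-1-en-2-yl)oxacyclododecan-2-one (formed as its disodium alkoxide) | O=C1OC(C(C)=C)CC[C@@](C)(O)[C@@H](O[Si](C)(C)C(C)(C)C)C[C@H](C(C)=C)CC[C@@]1(C)O | intermediate
26 | bis(trimethylsilyl) ether of 25 | O=C1OC(C(C)=C)CC[C@@](C)(O[Si](C)(C)C)[C@@H](O[Si](C)(C)C(C)(C)C)C[C@H](C(C)=C)CC[C@@]1(C)O[Si](C)(C)C | intermediate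
27 | 2-methylidene enol ether from 26 | C=C1OC(C(C)=C)CC[C@@](C)(O[Si](C)(C)C)[C@@H](O[Si](C)(C)C(C)(C)C)C[C@H](C(C)=C)CC[C@@]1(C)O[Si](C)(C)C | intermediate
28 | bis(trimethylsilyl) ether of 29 | O=C1CC/C(C)=C/CC[C@@](C)(O[Si](C)(C)C)[C@@H](O[Si](C)(C)C(C)(C)C)C[C@H](C(C)=C)CC[C@@]1(C)O[Si](C)(C)C | intermediate
29 | (2R,5R,7S,8R,11E)-7-(tert-butyldimethylsilyloxy)-2,8-dihydroxy-2,8,12-trimethyl-5-(prop-1-en-2-yl)cyclotetradec-11-en-1-one | O=C1CC/C(C)=C/CC[C@@](C)(O)[C@@H](O[Si](C)(C)C(C)(C)C)C[C@H](C(C)=C)CC[C@@]1(C)O | intermediate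
30 | oxolane-bridged ketone (4,7-ether, 8-OH, 12-OH, 3-OTBS, 1-isopropenyl) | O=C1CC[C@@](C)(O)[C@H]2CC[C@@](C)(O2)[C@@H](O[Si](C)(C)C(C)(C)C)C[C@H](C(C)=C)CC[C@@]1(C)O | intermediate
31 | allylic alcohol from 30 | O=C1CC[C@@](C)(O)[C@H]2CC[C@@](C)(O2)[C@@H](O[Si](C)(C)C(C)(C)C)C[C@H](C(=C)CO)CC[C@@]1(C)O | intermediate
32 | enal from 31 | O=C1CC[C@@](C)(O)[C@H]2CC[C@@](C)(O2)[C@@H](O[Si](C)(C)C(C)(C)C)C[C@H](C(=C)C=O)CC[C@@]1(C)O | intermediate
33 | acrylic acid (seco acid) | O=C1CC[C@@](C)(O)[C@H]2CC[C@@](C)(O2)[C@@H](O[Si](C)(C)C(C)(C)C)C[C@H](C(=C)C(O)=O)CC[C@@]1(C)O | intermediate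
34 | 2,4,6-trichlorobenzoic mixed anhydride of 33 | O=C1CC[C@@](C)(O)[C@H]2CC[C@@](C)(O2)[C@@H](O[Si](C)(C)C(C)(C)C)C[C@H](C(=C)C(=O)OC(=O)c3c(Cl)cc(Cl)cc3Cl)CC[C@@]1(C)O | intermediate
35 | 3-O-tert-butyldimethylsilyl ether of the target | C=C1C(=O)O[C@]2(C)CC[C@@H]1C[C@H](O[Si](C)(C)C(C)(C)C)[C@@]1(C)CC[C@@H](O1)[C@](C)(O)CCC2=O | intermediate
36 | CNP0266269.1 | C=C1C(=O)O[C@]2(C)CC[C@@H]1C[C@H](O)[C@@]1(C)CC[C@@H](O1)[C@](C)(O)CCC2=O | target

**Step count:** 21 steps in total. Longest linear sequence: 18 steps (steps 3–10 and 12–21, from carvone); steps 1–2 and 11 are side branches.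

**Steps most likely to fail, with fallbacks**

Step 14 (chromium-mediated addition to a lactol that sits mostly in its closed form). The fallback sets out from 18 and puts the Grignard addition before the dioxolanone is introduced. AcOH/THF/H2O gives lactol iodide F1. Isopropenylmagnesium bromide (THF, −78 → −20 °C) gives diol iodide F2. Me3SiOTf/2,6-lutidine gives bis(trimethylsilyl) ether F3. Alkylation of enolate 21 with F3 gives dioxolanone F4. PPTS/MeOH removes the two trimethylsilyl groups and the route is rejoined at 24.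

Step 15 (macrolactonisation by opening a hindered dioxolanone with a secondary alkoxide; oligomers or slow acyl transfer are possible). The fallback sets out from 24. LiOH in THF/H2O opens the dioxolanone to hydroxy acid F5. Shiina macrolactonisation (2-methyl-6-nitrobenzoic anhydride, DMAP, CH2Cl2, 1 mM) then gives 25 as an isolated compound. Me3SiOTf/2,6-lutidine converts it into 26, where the route is rejoined.

Step 16 (methylenation of a lactone carbonyl flanked by a quaternary carbon, then the ring-expanding Claisen). The fallback sets out from 24 and replaces it by a Carroll rearrangement. LiCH2CO2t-Bu (excess, THF, −78 °C) followed by Me3SiCl gives β-keto ester tris(trimethylsilyl) ether F6. K2CO3/MeOH at 0 °C frees only the secondary allylic hydroxyl, giving hydroxy β-keto ester F7. Heating in toluene (110 °C, 1 mM) generates the acylketene, which that hydroxyl traps to give 14-membered β-keto lactone F8. Further heating (xylene, 170 °C) brings about the Carroll [3,3]-rearrangement with loss of CO2, and the route is rejoined at 28.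

**Further compounds**
F1 | step 14 | lactol iodide (18 with OCH3 replaced by OH) | CC(=C)[C@H](CCI)C[C@H](O[Si](C)(C)C(C)(C)C)[C@@]1(C)CCC(O)O1
F2 | step 14 | diol iodide (C4 and C7 hydroxyls free) | CC(=C)[C@H](CCI)C[C@H](O[Si](C)(C)C(C)(C)C)[C@](C)(O)CCC(O)C(C)=C
F3 | step 14 | bis(trimethylsilyl) ether of F2 | CC(=C)[C@H](CCI)C[C@H](O[Si](C)(C)C(C)(C)C)[C@](C)(O[Si](C)(C)C)CCC(O[Si](C)(C)C)C(C)=C
F4 | step 14 | bis(trimethylsilyl) ether of 24 | C[C@]1(CC[C@H](C[C@H](O[Si](C)(C)C(C)(C)C)[C@](C)(O[Si](C)(C)C)CCC(O[Si](C)(C)C)C(C)=C)C(C)=C)O[C@@H](OC1=O)C(C)(C)C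
F5 | step 15 | (2R)-2-hydroxy-2-methyl acid from opening the dioxolanone of 24 | C[C@@](O)(CC[C@H](C[C@H](O[Si](C)(C)C(C)(C)C)[C@](C)(O)CCC(O)C(C)=C)C(C)=C)C(O)=O
F6 | step 16 | tert-butyl β-keto ester, tris(trimethylsilyl) ether | CC(C)(C)OC(=O)CC(=O)[C@](C)(O[Si](C)(C)C)CC[C@H](C[C@H](O[Si](C)(C)C(C)(C)C)[C@](C)(O[Si](C)(C)C)CCC(O[Si](C)(C)C)C(C)=C)C(C)=C
F7 | step 16 | tert-butyl β-keto ester with free C7 hydroxyl | CC(C)(C)OC(=O)CC(=O)[C@](C)(O[Si](C)(C)C)CC[C@H](C[C@H](O[Si](C)(C)C(C)(C)C)[C@](C)(O[Si](C)(C)C)CCC(O)C(C)=C)C(C)=C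
F8 | step 16 | 14-membered β-keto lactone | O=C1CC(=O)[C@](C)(O[Si](C)(C)C)CC[C@H](C[C@H](O[Si](C)(C)C(C)(C)C)[C@](C)(O[Si](C)(C)C)CCC(O1)C(C)=C)C(C)=C
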